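**Plan**

1. Locants: ring A = C1–C2–C3–C4–C5–C10 (C1–OH, C3–O-angelate, C4–Me, C5–Me), ring B = C5–C6–C7–C8–C9–C10 (C8=O, C7–C11). Retrosynthetic cuts, in order: C11–OO (ene reaction), C7–C11 (aldol), the angelate ester, then C2–C3 and C1–C10 together (ring A), then C4–C5 (Claisen).
2. Forward: ring B is 3-methylcyclohexenone. A Johnson–Claisen rearrangement attaches C3–C4 at C5 and makes the quaternary centre; allylic oxidation and ketalization install the masked C8 ketone. Ring A is then closed in one radical-chain annulation with phenyl vinyl sulfone, which supplies C1 and C2.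
3. Enabling feature: the acyl carbon C3 and the ring-B alkene carbon C10 are 1,4-related through C4 and quaternary C5 (a 4-pentenal with its alkene inside ring B). Because C5 is quaternary and C8 is a ketal carbon, the C9=C10 alkene has no allylic hydrogen and the acyl radical cannot close on it directly, so a two-carbon acceptor can be inserted between C3 and C10.
4. Stereochemistry: C5 comes from the (R)-allylic alcohol (CBS reduction) by suprafacial chirality transfer in the Claisen step; C4 by equilibration α to the C3 ketone; C3 by hydride attack anti to both methyls; C1 is relayed from the C3 hydroxyl by vanadium-directed epoxidation.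
5. The C1 hydroxyl and the C9=C10 bond are released together when the C8 ketone is unmasked (β,γ-epoxy ketone opening), after the angelate is already on C3, so the two hydroxyls never need to be differentiated. An isopropylidene at C7 and a singlet-oxygen ene reaction complete the dienone hydroperoxide.

Key step: step 6

Assumption: the SMILES is read as (1R,3S,4R,5R), i.e. the C1 hydroxyl, the C3 angelate and the C4 and C5 methyls all lie on one face, called β below; the locants of line 1 are used for all intermediates.

**Route**

Step 1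
Reactants: 1 3-methylcyclohex-2-en-1-one
Product: 2 (R)-3-methylcyclohex-2-en-1-ol
Conditions: (S)-2-methyl-CBS-oxazaborolidine (10 mol%), catecholborane (1.5 equiv), toluene, −78 °C; aq. NaOH work-up
Reagents that add atoms: none
Why: Corey–Bakshi–Shibata reduction: the oxazaborolidine-bound borane should deliver hydride to one face of the enone carbonyl (alkene arm as the large group, 1,2-addition), which sets the carbinol carbon (future C9) as R.

Step 2
Reactants: 2 (R)-3-methylcyclohex-2-en-1-ol, 3 triethyl orthopropionate
Product: 5 ethyl 2-[(1S)-1-methylcyclohex-2-en-1-yl]propanoate (both C4 epimers), via ketene acetal 4 (not isolated)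
Conditions: 3 (5 equiv), EtCO2H (5 mol%), 140 °C, EtOH distilled off
Reagents that add atoms: none
Why: Johnson–Claisen rearrangement: the [3,3] shift of ketene acetal 4 should form C4–C5 on the ring face that the C9–O bond leaves (suprafacial 1,3-chirality transfer), which creates the quaternary C5 in the target configuration and moves the alkene to C9=C10; the C4 epimer ratio does not matter because C4 is equilibrated in step 7.

Step 3
Reactants: 5 ethyl 2-[(1S)-1-methylcyclohex-2-en-1-yl]propanoate
Product: 6 ethyl 2-[(1S)-1-methyl-4-oxocyclohex-2-en-1-yl]propanoate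
Conditions: Rh2(cap)4 (cap = caprolactamate, 1 mol%), t-BuOOH (5 equiv), K2CO3, CH2Cl2, 25 °C
Reagents that add atoms: tert-butyl hydroperoxide, CC(C)(C)OO
Why: Allylic C–H oxidation by a tert-butylperoxyl radical chain: the ring alkene has allylic hydrogens only at C8, because its other neighbour C5 is quaternary, so the C8 ketone (enone) should form regiospecifically.

Step 4
Reactants: 6 ethyl 2-[(1S)-1-methyl-4-oxocyclohex-2-en-1-yl]propanoate
Product: 7 ethyl 2-[(8S)-8-methyl-1,4-dioxaspiro[4.5]dec-6-en-8-yl]propanoate
Conditions: Me3SiOCH2CH2OSiMe3 (2 equiv), Me3SiOTf (5 mol%), CH2Cl2, −78 → −20 °C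
Reagents that add atoms: 1,2-bis(trimethylsilyloxy)ethane, C[Si](C)(C)OCCO[Si](C)(C)C
Why: Silyl-triflate-catalysed ketalization of the enone under aprotic conditions: the C8 carbonyl is masked as the dioxolane while the C9=C10 bond stays in place (it cannot move toward quaternary C5) and the ester is untouched.

Step 5
Reactants: 7 ethyl 2-[(8S)-8-methyl-1,4-dioxaspiro[4.5]dec-6-en-8-yl]propanoate
Product: 8 2-[(8S)-8-methyl-1,4-dioxaspiro[4.5]dec-6-en-8-yl]propanal (both C4 epimers)
Conditions: i-Bu2AlH (1.1 equiv), CH2Cl2, −78 °C; aq. potassium sodium tartrate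
Reagents that add atoms: none
Why: Partial reduction of the ester with i-Bu2AlH: the tetrahedral aluminium hemiacetal of this hindered α-branched ester should persist at −78 °C and give the aldehyde on work-up, the ketal being inert.

Step 6
Reactants: 8 2-[(8S)-8-methyl-1,4-dioxaspiro[4.5]dec-6-en-8-yl]propanal, 9 phenyl vinyl sulfone
Product: 10 8,8-(ethylenedioxy)-4,5β-dimethyl-1-(phenylsulfonyl)-cis-decalin-3-one (H-10 cis to the C5 methyl; epimers at C1 and C4)
Conditions: 9 (3 equiv), (t-BuO)3SiSH (10 mol%), di-tert-butyl hyponitrite (5 mol%), dioxane, 60 °C, 8 added over 6 h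
Reagents that add atoms: none
Why: Proposed new method: a thiol-catalysed radical chain is expected in which the thiyl radical abstracts the formyl hydrogen of 8, the nucleophilic acyl radical (C3) adds to the unsubstituted carbon of the electron-poor alkene 9 (C2–C3 bond), and the electrophilic α-sulfonyl radical (C1) then attacks C10 of the ring-B alkene (C1–C10 bond) before the resulting nucleophilic C9 radical takes hydrogen from the thiol. The closest known reactions are the thiol-catalysed radical-chain hydroacylation of vinyl sulfones and the tin- or silane-mediated annulations in which an acyl-radical adduct cyclizes onto a tethered alkene. Ring A is the only ring closed, in the 6-exo-trig mode, the attack on C10 coming from the face that carries the C4–C5 tether, hence the cis ring fusion. The new stereocentres C1 and C10 are deliberately left uncontrolled, because both become sp2 in step 7, while C5 is untouched and C4 is equilibrated later. The step needs addition to 9 to outrun decarbonylation of the α-branched acyl radical (excess 9, 60 °C) and ring closure to outrun hydrogen transfer to the α-sulfonyl radical, which is secured by the polarity mismatch of this radical with the thiol, by slow addition of 8 and by the quaternary C5 next to the tether (gem-dialkyl effect). Regioselectivity for C10 over C9 follows from ring size (6-exo against 7-endo), direct closure of the acyl radical on the alkene would need a four-membered ring, and the alkene has no allylic hydrogen (C8 is the ketal carbon, C5 is quaternary), so allylic abstraction is excluded.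

Step 7
Reactants: 10 8,8-(ethylenedioxy)-4,5β-dimethyl-1-(phenylsulfonyl)-cis-decalin-3-one
Product: 12 8,8-(ethylenedioxy)-4β,5β-dimethyl-octal-1(10)-en-3-one, via conjugated enone 11 (not isolated)
Conditions: KOt-Bu (3 equiv), t-BuOH/THF, 0 → 25 °C; then poured into cold 10% aq. AcOH
Reagents that add atoms: none
Why: E1cB loss of benzenesulfinate gives enone 11, whose potassium dienolate (γ-deprotonation at C10) is protonated kinetically at C2 to give the β,γ-enone (base-mediated deconjugation); under the same conditions C4, α to the ketone, should equilibrate to the more stable epimer with its methyl equatorial and cis to the C5 methyl.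

Step 8
Reactants: 12 8,8-(ethylenedioxy)-4β,5β-dimethyl-octal-1(10)-en-3-one
Product: 13 8,8-(ethylenedioxy)-4β,5β-dimethyl-octal-1(10)-en-3β-ol
Conditions: LiBH(s-Bu)3 (1.2 equiv), THF, −78 °C
Reagents that add atoms: none
Why: Ketone reduction with a bulky hydride: attack on C3 from the α face, anti to the adjacent C4 methyl and to the axial C5 methyl, should give the axial 3β-alcohol, cis to both methyls.

Step 9
Reactants: 13 8,8-(ethylenedioxy)-4β,5β-dimethyl-octal-1(10)-en-3β-ol
Product: 14 1β,10β-epoxy-8,8-(ethylenedioxy)-4β,5β-dimethyldecalin-3β-ol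
Conditions: VO(acac)2 (5 mol%), t-BuOOH (1.5 equiv), CH2Cl2, 0 → 25 °C
Reagents that add atoms: tert-butyl hydroperoxide, CC(C)(C)OO
Why: Vanadium-catalysed hydroxyl-directed epoxidation: the vanadate ester of the homoallylic, pseudo-axial 3β-hydroxyl should deliver the peroxide oxygen to the same (β) face of the C1=C10 alkene, which sets C1 (and transiently C10) from C3.

Step 10
Reactants: 14 1β,10β-epoxy-8,8-(ethylenedioxy)-4β,5β-dimethyldecalin-3β-ol, 15 angelic acid [(Z)-2-methylbut-2-enoic acid]
Product: 17 1β,10β-epoxy-8,8-(ethylenedioxy)-4β,5β-dimethyldecalin-3β-yl angelate, via mixed anhydride 16 (not isolated)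
Conditions: 15 (3 equiv), 2,4,6-Cl3C6H2COCl, Et3N, toluene, 25 °C; then 14, 80 °C
Reagents that add atoms: none
Why: Yamaguchi esterification without a nucleophilic amine catalyst: the mixed anhydride should acylate the hindered 3β-hydroxyl at the angeloyl carbonyl under conditions expected to retain the (Z)-alkene of the angelate; no stereocentre is touched.

Step 11
Reactants: 17 1β,10β-epoxy-8,8-(ethylenedioxy)-4β,5β-dimethyldecalin-3β-yl angelate
Product: 19 3β-angeloyloxy-1β-hydroxy-4β,5β-dimethyl-octal-9-en-8-one, via epoxy ketone 18 (not isolated)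
Conditions: PdCl2(MeCN)2 (5 mol%), acetone/H2O (20:1), 25 °C; then Et3N (2 equiv), 25 °C
Reagents that add atoms: water, O
Why: Neutral deketalization unmasks the C8 ketone, and the β,γ-epoxy ketone 18 opens by E1cB elimination (C9 enolate, C10–O cleavage) to the γ-hydroxy enone, so that the C9=C10 bond and the free 1β-hydroxyl appear together with the C1–O bond, and hence the C1 configuration, untouched.

Step 12
Reactants: 19 3β-angeloyloxy-1β-hydroxy-4β,5β-dimethyl-octal-9-en-8-one, 20 acetone
Product: 21 3β-angeloyloxy-1β-hydroxy-7-(2-hydroxypropan-2-yl)-4β,5β-dimethyl-octal-9-en-8-one (C7 epimers)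
Conditions: LiN(SiMe3)2 (2.2 equiv), THF, −78 °C; ZnCl2 (2.2 equiv); 20 (5 equiv), −78 → −40 °C; aq. NH4Cl
Reagents that add atoms: none
Why: Aldol addition of the kinetic cross-conjugated enolate: after the C1 alkoxide forms, the amide base removes an α′ hydrogen at C7 (the only enolizable position of the enone) and the zinc enolate adds to acetone; the hindered silylamide is not expected to attack or deprotonate the angelate at −78 °C, and the C7 stereocentre is lost in step 13.

Step 13
Reactants: 21 3β-angeloyloxy-1β-hydroxy-7-(2-hydroxypropan-2-yl)-4β,5β-dimethyl-octal-9-en-8-one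
Product: 22 3β-angeloyloxy-1β-hydroxyeremophila-7(11),9-dien-8-one
Conditions: p-TsOH·H2O (10 mol%), benzene, 40 °C
Reagents that add atoms: none
Why: Acid-catalysed dehydration of the tertiary β-hydroxy ketone: loss of water should give the conjugated tetrasubstituted C7=C11 isopropylidene, while the secondary C1 alcohol, whose cation would be destabilized by the enone, is left.

Step 14
Reactants: 22 3β-angeloyloxy-1β-hydroxyeremophila-7(11),9-dien-8-one
Product: 23 (1R,3S,4R,5R)-3-angeloyloxy-1-hydroxy-11-hydroperoxyeremophila-6,9-dien-8-one (CNP0300636.1)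
Conditions: O2, tetraphenylporphyrin (1 mol%), visible light, CH2Cl2, −20 °C
Reagents that add atoms: dioxygen, O=O
Why: Schenck ene reaction of singlet oxygen: on the α,β-unsaturated ketone the hydrogen is taken from the alkyl group geminal to the carbonyl (C6), oxygen binds to C11 and the double bond moves to C6=C7, which gives the tertiary hydroperoxide and the cross-conjugated dienone; the tetrasubstituted alkene should react well ahead of the angelate and the C9=C10 enone alkene.

**Compound list**

1 | 3-methylcyclohex-2-en-1-one | CC1=CC(=O)CCC1 | starting material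
2 | (R)-3-methylcyclohex-2-en-1-ol | O[C@H]1C=C(C)CCC1 | intermediate
3 | triethyl orthopropionate | CCC(OCC)(OCC)OCC | starting material
4 | ketene acetal, (R)-1-[(1-ethoxyprop-1-en-1-yl)oxy]-3-methylcyclohex-2-ene | CC=C(OCC)O[C@H]1C=C(C)CCC1 | intermediate (not isolated)
5 | ethyl 2-[(1S)-1-methylcyclohex-2-en-1-yl]propanoate (C4 epimers) | CCOC(=O)C(C)[C@]1(C)C=CCCC1 | intermediate
6 | ethyl 2-[(1S)-1-methyl-4-oxocyclohex-2-en-1-yl]propanoate | CCOC(=O)C(C)[C@]1(C)C=CC(=O)CC1 | intermediate
7 | ethyl 2-[(8S)-8-methyl-1,4-dioxaspiro[4.5]dec-6-en-8-yl]propanoate | CCOC(=O)C(C)[C@]1(C)C=CC2(OCCO2)CC1 | intermediate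
8 | 2-[(8S)-8-methyl-1,4-dioxaspiro[4.5]dec-6-en-8-yl]propanal | O=CC(C)[C@]1(C)C=CC2(OCCO2)CC1 | intermediate
9 | phenyl vinyl sulfone | C=CS(=O)(=O)c1ccccc1 | starting material
10 | 8,8-(ethylenedioxy)-4,5β-dimethyl-1-(phenylsulfonyl)-cis-decalin-3-one (epimers at C1 and C4) | O=C1CC(S(=O)(=O)c2ccccc2)[C@@H]3CC4(OCCO4)CC[C@]3(C)C1C | intermediate
11 | 8,8-(ethylenedioxy)-4β,5β-dimethyl-cis-decal-1-en-3-one | O=C1C=C[C@@H]2CC3(OCCO3)CC[C@]2(C)[C@H]1C | intermediate (not isolated)
12 | 8,8-(ethylenedioxy)-4β,5β-dimethyl-octal-1(10)-en-3-one | O=C1CC=C2CC3(OCCO3)CC[C@]2(C)[C@H]1C | intermediate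
13 | 8,8-(ethylenedioxy)-4β,5β-dimethyl-octal-1(10)-en-3β-ol | O[C@H]1CC=C2CC3(OCCO3)CC[C@]2(C)[C@H]1C | intermediate
14 | 1β,10β-epoxy-8,8-(ethylenedioxy)-4β,5β-dimethyldecalin-3β-ol | O[C@H]1C[C@H]2O[C@]23CC4(OCCO4)CC[C@]3(C)[C@H]1C | intermediate
15 | angelic acid, (Z)-2-methylbut-2-enoic acid | C/C=C(/C)C(=O)O | starting material
16 | angelic 2,4,6-trichlorobenzoic anhydride | C/C=C(/C)C(=O)OC(=O)c1c(Cl)cc(Cl)cc1Cl | intermediate (not isolated)
17 | 1β,10β-epoxy-8,8-(ethylenedioxy)-4β,5β-dimethyldecalin-3β-yl angelate | C/C=C(/C)C(=O)O[C@H]1C[C@H]2O[C@]23CC4(OCCO4)CC[C@]3(C)[C@H]1C | intermediate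
18 | 3β-angeloyloxy-1β,10β-epoxy-4β,5β-dimethyldecalin-8-one | C/C=C(/C)C(=O)O[C@H]1C[C@H]2O[C@]23CC(=O)CC[C@]3(C)[C@H]1C | intermediate (not isolated)
19 | 3β-angeloyloxy-1β-hydroxy-4β,5β-dimethyl-octal-9-en-8-one | C/C=C(/C)C(=O)O[C@H]1C[C@@H](O)C2=CC(=O)CC[C@]2(C)[C@H]1C | intermediate
20 | acetone | CC(C)=O | starting material
21 | 3β-angeloyloxy-1β-hydroxy-7-(2-hydroxypropan-2-yl)-4β,5β-dimethyl-octal-9-en-8-one (C7 epimers) | C/C=C(/C)C(=O)O[C@H]1C[C@@H](O)C2=CC(=O)C(C(C)(C)O)C[C@]2(C)[C@H]1C | intermediate
22 | 3β-angeloyloxy-1β-hydroxyeremophila-7(11),9-dien-8-one | C/C=C(/C)C(=O)O[C@H]1C[C@@H](O)C2=CC(=O)C(=C(C)C)C[C@]2(C)[C@H]1C | intermediate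
23 | (1R,3S,4R,5R)-3-angeloyloxy-1-hydroxy-11-hydroperoxyeremophila-6,9-dien-8-one | C/C=C(/C)C(=O)O[C@H]1C[C@@H](O)C2=CC(=O)C(C(C)(C)OO)=C[C@]2(C)[C@H]1C | target

**Summary**

Total step count: 14. Longest linear sequence: 14 steps (from 1).

Steps most likely to fail:

1. Step 6 (proposed new method). What may go wrong: hydrogen transfer to the α-sulfonyl radical before ring closure (open-chain keto sulfone only), or decarbonylation of the acyl radical. Fallback with known chemistry, from 8 back to 11: CH2=CHMgBr adds to 8 to give the allylic alcohol F1; Dess–Martin oxidation gives the vinyl ketone F2; an iron-hydride hydrogen-atom-transfer reductive olefin–enone coupling (Fe(acac)3, PhSiH3, EtOH, 60 °C) closes ring A by 6-endo Giese attack of the C10 radical on the enone terminus C1 to give the cis-decalone F3; LiN(i-Pr)2 and Me3SiCl give the less substituted silyl enol ether F4; Saegusa–Ito oxidation with Pd(OAc)2 returns enone 11, which is then treated with KOt-Bu as in step 7.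

2. Step 9. What may go wrong: poor facial selectivity, because steric shielding of the β face by the axial C5 methyl opposes delivery from the 3β-hydroxyl.

3. Step 10. What may go wrong: isomerization of the angeloyl group to the tigloyl group during activation, or slow acylation of the hindered axial hydroxyl with loss of the epoxide at 80 °C. Fallback, from 14 back to 17: 14 is esterified at 25 °C with 2-[bis(2,2,2-trifluoroethoxy)phosphoryl]propanoic acid (dicyclohexylcarbodiimide, 4-dimethylaminopyridine) to give the phosphonopropionate F5, and a Still–Gennari olefination with acetaldehyde (KN(SiMe3)2, 18-crown-6, THF, −78 °C) builds the (Z)-2-methylbut-2-enoate on the molecule to give 17.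

**Further compounds**

F1 | step 6 | 4-[(8S)-8-methyl-1,4-dioxaspiro[4.5]dec-6-en-8-yl]pent-1-en-3-ol | C=CC(O)C(C)[C@]1(C)C=CC2(OCCO2)CC1
F2 | step 6 | 4-[(8S)-8-methyl-1,4-dioxaspiro[4.5]dec-6-en-8-yl]pent-1-en-3-one | C=CC(=O)C(C)[C@]1(C)C=CC2(OCCO2)CC1
F3 | step 6 | 8,8-(ethylenedioxy)-4,5β-dimethyl-cis-decalin-3-one | O=C1CC[C@@H]2CC3(OCCO3)CC[C@]2(C)C1C
F4 | step 6 | 8,8-(ethylenedioxy)-4,5β-dimethyl-3-(trimethylsilyloxy)-cis-decal-2-ene | C[Si](C)(C)OC1=CC[C@@H]2CC3(OCCO3)CC[C@]2(C)C1C
F5 | step 10 | 1β,10β-epoxy-8,8-(ethylenedioxy)-4β,5β-dimethyldecalin-3β-yl 2-[bis(2,2,2-trifluoroethoxy)phosphoryl]propanoate | CC(C(=O)O[C@H]1C[C@H]2O[C@]23CC4(OCCO4)CC[C@]3(C)[C@H]1C)P(=O)(OCC(F)(F)F)OCC(F)(F)F
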